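The ten-membered carbocycle is closed last, across the two carbinol carbons C8 and C9. Because C9 is allylic to the C1=C10 acrylate, the unit C8(O)–C9(O)–C10=C1 of the ring is the retron of a γ-oxyallylmetal adding to an aldehyde. A chromium cross-pinacol-type macrocyclisation of a seco-dialdehyde (enal C1=C10(CO2Me)–C9HO, aldehyde C8 on the finished 6,12-lactone) should close the ring, set C8 and C9, re-form the ring-cis alkene and leave O8 free but O9 silylated, ready for methacrylate and acetate. The precursor comes from nerol: Sharpless epoxidation sets C4/C5, and C6, C7, C8 and C9 are relayed from it by substrate control.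

Key step: step 11

Remark: germacrane numbering is used (ring C1–C10; C1=C10 bears C14O2Me; epoxide C4–C5 with methyl C15 on C4; lactone O6–C12(=O)–C11(=C13H2)–C7; O8 methacrylate, O9 acetate; α/β as in the usual drawing with H7 α), and the alkene of 8, 9 and 13–16 is drawn as its expected major isomer, any minor isomer being carried along because step 11 re-forms this double bond.

Step 1
Reactants: 1 nerol, (2Z)-3,7-dimethylocta-2,6-dien-1-ol
Product: 2 (2S,3R)-2,3-epoxynerol, [(2S,3R)-3-methyl-3-(4-methylpent-3-en-1-yl)oxiran-2-yl]methanol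
Conditions: Ti(OiPr)4 (cat.), L-(+)-diethyl tartrate (cat.), t-BuOOH, 4 Å molecular sieves, CH2Cl2, −20 °C
Reagents that add atoms: tert-butyl hydroperoxide, CC(C)(C)OO
Why: Sharpless asymmetric epoxidation: the titanium–L-(+)-tartrate catalyst delivers oxygen to one face of the allylic C4=C5 alkene only (the isolated C1 alkene is not epoxidised), which sets C4 and C5 by catalyst control and keeps the cis relationship of C3 and C6 from the Z-alkene.

Step 2
Reactants: 2 (2S,3R)-2,3-epoxynerol
Product: 4 3-[(2R,3S)-3-(hydroxymethyl)-2-methyloxiran-2-yl]propanal, via secondary ozonide 3 (not isolated)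
Conditions: O3, CH2Cl2, −78 °C; then Me2S, −78 °C to rt
Reagents that add atoms: ozone, [O-][O+]=O
Why: Ozonolysis with reductive work-up cleaves the one remaining alkene to the C1 aldehyde and leaves the epoxy alcohol and its stereocentres untouched.

Step 3
Reactants: 4 3-[(2R,3S)-3-(hydroxymethyl)-2-methyloxiran-2-yl]propanal; 5 trimethyl 2-phosphonoacrylate; 6 4-methoxybenzyl alcohol
Product: 8 methyl (2E)-5-[(2R,3S)-3-(hydroxymethyl)-2-methyloxiran-2-yl]-2-{[(4-methoxybenzyl)oxy]methyl}pent-2-enoate, via sodium phosphonate carbanion 7 (not isolated)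
Conditions: 6, NaH, THF, 0 °C; then 5; then 4, 0 °C to rt
Reagents that add atoms: none
Why: Tandem oxa-Michael addition/Horner–Wadsworth–Emmons olefination: the alkoxide of 6 adds to 5 to give the stabilised phosphonate carbanion 7, which olefinates the aldehyde and so installs C10, C14 and the protected C9 in one flask; the alkene geometry is immaterial because step 11 re-forms this double bond.

Step 4
Reactants: 8 methyl (2E)-5-[(2R,3S)-3-(hydroxymethyl)-2-methyloxiran-2-yl]-2-{[(4-methoxybenzyl)oxy]methyl}pent-2-enoate
Product: 9 methyl (2E)-5-[(2R,3R)-3-formyl-2-methyloxiran-2-yl]-2-{[(4-methoxybenzyl)oxy]methyl}pent-2-enoate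
Conditions: Dess–Martin periodinane, pyridine, CH2Cl2, 0 °C
Reagents that add atoms: none
Why: Dess–Martin oxidation turns the primary epoxy alcohol into the epoxy aldehyde under buffered conditions that do not epimerise C5 (its changed descriptor is only formal).

Step 5
Reactants: 10 furan-2(5H)-one
Product: 11 3-(hydroxymethyl)furan-2(5H)-one
Conditions: aqueous formaldehyde, imidazole (cat.), THF/H2O, rt
Reagents that add atoms: formaldehyde, C=O
Why: Morita–Baylis–Hillman hydroxymethylation at the α-carbon of the butenolide with formaldehyde, which creates no stereocentre.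

Step 6
Reactants: 11 3-(hydroxymethyl)furan-2(5H)-one
Product: 12 3-(bromomethyl)furan-2(5H)-one
Conditions: CBr4, PPh3, CH2Cl2, 0 °C
Reagents that add atoms: tetrabromomethane, BrC(Br)(Br)Br
Why: Appel bromination of the primary allylic alcohol gives the bromide with the conjugated ring alkene retained.

Step 7
Reactants: 9 methyl (2E)-5-[(2R,3R)-3-formyl-2-methyloxiran-2-yl]-2-{[(4-methoxybenzyl)oxy]methyl}pent-2-enoate; 12 3-(bromomethyl)furan-2(5H)-one
Product: 13 lactone A, methyl (2E)-5-[(2R,3S)-3-{(S)-hydroxy[(3R)-4-methylidene-5-oxooxolan-3-yl]methyl}-2-methyloxiran-2-yl]-2-{[(4-methoxybenzyl)oxy]methyl}pent-2-enoate (C6 S, C7 R)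
Conditions: Zn dust, THF/saturated aqueous NH4Cl, 0 °C
Reagents that add atoms: none
Why: Barbier-type 2-(alkoxycarbonyl)allylation in which the allylzinc from 12 adds through its ring β-carbon (SE2') via a Zimmerman–Traxler chair: the butenolide ring fixes C8 trans to the CH2Zn carbon (E-crotyl geometry), so C6 and C7 are formed anti, and Felkin–Anh attack anti to the epoxide C5–O bond sets C6 relative to C5.

Step 8
Reactants: 13 lactone A
Product: 14 lactone B, methyl (2E)-5-[(2R,3S)-3-[(2S,3R)-3-(hydroxymethyl)-4-methylidene-5-oxooxolan-2-yl]-2-methyloxiran-2-yl]-2-{[(4-methoxybenzyl)oxy]methyl}pent-2-enoate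
Conditions: DBU (cat.), CH2Cl2, rt
Reagents that add atoms: none
Why: Base-catalysed translactonisation (intramolecular transesterification): the C6 alkoxide attacks C12 and releases the primary C8 alcohol to give the trans-disubstituted 6,12-lactone, favoured because both ring substituents lie trans and the crowded secondary carbinol is relieved; no stereocentre is touched, the anti relationship from step 7 becoming the trans ring fusion.

Step 9
Reactants: 14 lactone B
Product: 15 diol, methyl (2E)-2-(hydroxymethyl)-5-[(2R,3S)-3-[(2S,3R)-3-(hydroxymethyl)-4-methylidene-5-oxooxolan-2-yl]-2-methyloxiran-2-yl]pent-2-enoate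
Conditions: DDQ, CH2Cl2/pH 7 buffer, 0 °C
Reagents that add atoms: none
Why: Oxidative cleavage of the 4-methoxybenzyl ether by DDQ (hydride abstraction to the benzylic oxocarbenium ion, then hydrolysis) frees the C9 alcohol without affecting epoxide, lactone or acrylate units.

Step 10
Reactants: 15 diol
Product: 16 seco-dialdehyde, methyl (2E)-2-formyl-5-[(2R,3S)-3-[(2S,3S)-3-formyl-4-methylidene-5-oxooxolan-2-yl]-2-methyloxiran-2-yl]pent-2-enoate
Conditions: Dess–Martin periodinane (excess), pyridine, CH2Cl2, 0 °C; filtered and used at once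
Reagents that add atoms: none
Why: Dess–Martin oxidation of both primary alcohols gives the enal at C9 and the aldehyde at C8 under pyridine-buffered, nearly neutral conditions, so that C7 (now α to an aldehyde) should not epimerise when the crude product is used at once.

Step 11
Reactants: 16 seco-dialdehyde
Product: 18 ten-membered 8β-hydroxy-9α-(triethylsilyloxy) lactone (21 with OH at C8 and OSiEt3 at C9; all stereocentres and the ring-cis C1=C10 as in 21), via γ-siloxyallylchromium 17 (not isolated)
Conditions: CrCl2 (6 equiv), Et3SiCl (1.1 equiv), DMF, rt; 16 added by syringe pump (final 2 mM); aqueous pH 7 work-up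
Reagents that add atoms: chlorotriethylsilane, CC[Si](Cl)(CC)CC
Why: CrCl2 transfers one electron to the alkylidene formylacetate, the only easily reduced π system of 16, the ketyl oxygen O9 is silylated, and a second CrCl2 captures the allyl radical at C1 to give the γ-siloxyallylchromium 17, which adds through C9 to the C8 aldehyde in a chair-like six-membered transition state (SE2', metal on O8) and re-forms C1=C10. The closest known reaction is the CrCl2/silyl chloride cross-pinacol-type coupling of α-substituted enals with aliphatic aldehydes, known between two molecules and within one, itself a Nozaki–Hiyama–Kishi-type allylation. The ten-membered carbocycle closes by 10-exo-trig attack on the C8 carbonyl with the allyl unit C9–C10–C1 ending inside the ring, so that C2 must sit pseudo-axial on C1, which gives the ring-cis C1=C10 (C2 cis to C9, trans to CO2Me) and also avoids 1,2-strain with the C10 ester. C9 is set by the chair: the siloxy group lies anti to the ester in the β-siloxyacrylate (syn to C1) and C7 is equatorial on C8, hence the 8,9-threo (8β,9α) relationship; C8 is set by the C7 stereocentre, the lactone carbon C11 standing anti to the incoming C9 and C9 passing H7 (Felkin–Anh), the gauche C6–C7–C8–C9 arrangement that the tether through C6 allows. The step needs chemoselection between two aldehydes (secured because only the conjugated one is reduced by CrCl2), mono-silylation at O9 (about one equivalent of Et3SiCl; the trivalent chromium alkoxide at O8 is hydrolysed on work-up) and ring closure over oligomerisation (slow addition, high dilution, and the bias of the trans-lactone and cis-epoxide).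

Step 12
Reactants: 18 ten-membered 8β-hydroxy-9α-(triethylsilyloxy) lactone
Product: 19 8β-methacrylate 9α-triethylsilyl ether (21 with OSiEt3 in place of the acetate)
Conditions: methacrylic anhydride, Et3N, DMAP (cat.), CH2Cl2, 0 °C
Reagents that add atoms: methacrylic anhydride, C=C(C)C(=O)OC(=O)C(C)=C
Why: DMAP-catalysed acylation of the free C8 hydroxyl with the anhydride proceeds with retention at C8 and leaves the silyl ether at O9 in place.

Step 13
Reactants: 19 8β-methacrylate 9α-triethylsilyl ether
Product: 20 8β-methacrylate 9α-alcohol (21 with OH in place of the acetate)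
Conditions: HF·pyridine, pyridine, THF, 0 °C
Reagents that add atoms: none
Why: Fluoride-induced cleavage of the triethylsilyl ether, buffered with pyridine so that the epoxide survives and the methacrylate does not migrate.

Step 14
Reactants: 20 8β-methacrylate 9α-alcohol
Product: 21 target, methyl (1S,2S,4R,7E,9S,10S,11R)-9-acetyloxy-4-methyl-12-methylidene-10-[(2-methylprop-2-enoyl)oxy]-13-oxo-3,14-dioxatricyclo[9.3.0.0(2,4)]tetradec-7-ene-8-carboxylate
Conditions: Ac2O, pyridine, DMAP (cat.), CH2Cl2, 0 °C
Reagents that add atoms: acetic anhydride, CC(=O)OC(C)=O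
Why: Acetylation of the allylic C9 hydroxyl (nucleophilic catalysis by DMAP) with retention completes the target.

Compound list
1 | nerol, (2Z)-3,7-dimethylocta-2,6-dien-1-ol | CC(C)=CCC/C(C)=C\CO | starting material
2 | (2S,3R)-2,3-epoxynerol | CC(C)=CCC[C@@]1(C)O[C@H]1CO | intermediate
3 | secondary ozonide of 2 (3,3-dimethyl-1,2,4-trioxolane at C1, both C1 epimers) | CC1(C)OOC(CC[C@@]2(C)O[C@H]2CO)O1 | intermediate
4 | 3-[(2R,3S)-3-(hydroxymethyl)-2-methyloxiran-2-yl]propanal | O=CCC[C@@]1(C)O[C@H]1CO | intermediate
5 | trimethyl 2-phosphonoacrylate, methyl 2-(dimethoxyphosphoryl)prop-2-enoate | COC(=O)C(=C)P(=O)(OC)OC | starting material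
6 | 4-methoxybenzyl alcohol | COc1ccc(CO)cc1 | starting material
7 | sodium salt of the carbanion of methyl 2-(dimethoxyphosphoryl)-3-[(4-methoxybenzyl)oxy]propanoate | COC(=O)[C-](COCc1ccc(OC)cc1)P(=O)(OC)OC.[Na+] | intermediate
8 | methyl (2E)-5-[(2R,3S)-3-(hydroxymethyl)-2-methyloxiran-2-yl]-2-{[(4-methoxybenzyl)oxy]methyl}pent-2-enoate | COC(=O)/C(COCc1ccc(OC)cc1)=C/CC[C@@]1(C)O[C@H]1CO | intermediate
9 | methyl (2E)-5-[(2R,3R)-3-formyl-2-methyloxiran-2-yl]-2-{[(4-methoxybenzyl)oxy]methyl}pent-2-enoate | COC(=O)/C(COCc1ccc(OC)cc1)=C/CC[C@@]1(C)O[C@H]1C=O | intermediate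
10 | furan-2(5H)-one | O=C1OCC=C1 | starting material
11 | 3-(hydroxymethyl)furan-2(5H)-one | O=C1OCC=C1CO | intermediate
12 | 3-(bromomethyl)furan-2(5H)-one | O=C1OCC=C1CBr | intermediate
13 | lactone A (8,12-lactone with free C6 hydroxyl; C6 S, C7 R) | COC(=O)/C(COCc1ccc(OC)cc1)=C/CC[C@@]1(C)O[C@H]1[C@@H](O)[C@H]1COC(=O)C1=C | intermediate
14 | lactone B (trans-6,12-lactone with free C8 hydroxyl) | COC(=O)/C(COCc1ccc(OC)cc1)=C/CC[C@@]1(C)O[C@H]1[C@H]1OC(=O)C(=C)[C@@H]1CO | intermediate
15 | diol (C8 and C9 primary alcohols) | COC(=O)/C(CO)=C/CC[C@@]1(C)O[C@H]1[C@H]1OC(=O)C(=C)[C@@H]1CO | intermediate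
16 | seco-dialdehyde (C8 aldehyde, C9 enal) | COC(=O)/C(C=O)=C/CC[C@@]1(C)O[C@H]1[C@H]1OC(=O)C(=C)[C@@H]1C=O | intermediate
17 | γ-siloxyallylchromium dichloride (Cr on C1, C1 configuration labile, OSiEt3 syn to C1) | CC[Si](CC)(CC)O/C=C(/C(=O)OC)C([Cr](Cl)Cl)CC[C@@]1(C)O[C@H]1[C@H]1OC(=O)C(=C)[C@@H]1C=O | intermediate
18 | ten-membered 8β-hydroxy-9α-(triethylsilyloxy) lactone | O[C@H]1[C@H]2C(=C)C(=O)O[C@@H]2[C@@H]2O[C@]2(C)CC/C=C(/C(=O)OC)[C@@H]1O[Si](CC)(CC)CC | intermediate
19 | 8β-methacrylate 9α-triethylsilyl ether | C=C(C)C(=O)O[C@H]1[C@H]2C(=C)C(=O)O[C@@H]2[C@@H]2O[C@]2(C)CC/C=C(/C(=O)OC)[C@@H]1O[Si](CC)(CC)CC | intermediate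
20 | 8β-methacrylate 9α-alcohol | C=C(C)C(=O)O[C@H]1[C@H]2C(=C)C(=O)O[C@@H]2[C@@H]2O[C@]2(C)CC/C=C(/C(=O)OC)[C@@H]1O | intermediate
21 | target CNP0153978.8 | C=C(C)C(=O)O[C@H]1[C@H]2C(=C)C(=O)O[C@@H]2[C@@H]2O[C@]2(C)CC/C=C(/C(=O)OC)[C@@H]1OC(C)=O | target

Total step count: 14. Longest linear sequence: 12 steps (steps 1–4 and 7–14, from nerol).

Steps most likely to fail

Step 11. The closure may suffer from poor facial selectivity at the C8 aldehyde, the ring then closing to the 8,9-erythro series. The fallback sets out from 16: the same closure would give the 8α-hydroxy epimer F1. F1 is not acylated with retention but esterified with inversion under Mitsunobu conditions (methacrylic acid, PPh3, diisopropyl azodicarboxylate, toluene, 0 °C). This installs the methacrylate and corrects C8 in one operation and comes back to the route at 19.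

Step 10. The new C8 aldehyde may enolise toward C7 during oxidation or handling, with migration of the exocyclic alkene into the lactone ring, epimerisation at C7 or β-elimination of the lactone oxygen. The fallback sets out from 15 and masks the methylene lactone first. Conjugate addition of thiophenol (Et3N cat., CH2Cl2, 0 °C) gives the sulfide F2, a mixture of C11 epimers, in which the alkene whose migration into conjugation drives the decomposition is absent. Dess–Martin oxidation then gives the masked dialdehyde F3. The CrCl2/Et3SiCl closure of step 11 gives the masked macrocycle F4. Oxidation with mCPBA (1 equiv, −78 °C) gives the sulfoxide F5. Thermal syn-elimination (toluene, 100 °C) restores the C11=C13 methylene and comes back to the route at 18.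

Step 8. The acyl migration may stop at an unfavourable equilibrium between lactone A and lactone B, or the C6 alkoxide may instead shift the epoxide. The fallback sets out from 13 and replaces thermodynamic equilibration by kinetic trapping. With TBSCl, imidazole and catalytic DBU in DMF, the primary C8 alkoxide of lactone B is silylated as it forms, while the hindered C6 hydroxyl of lactone A is not, which gives the silyl ether F6. HF·pyridine then cleaves the silyl ether and comes back to the route at 14.

Further compounds
F1 | step 11 | 8α-hydroxy epimer of 18 (C8 epimer, 9α-OSiEt3) | O[C@@H]1[C@H]2C(=C)C(=O)O[C@@H]2[C@@H]2O[C@]2(C)CC/C=C(/C(=O)OC)[C@@H]1O[Si](CC)(CC)CC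
F2 | step 10 | thiophenol adduct of 15 at C13 (C11 epimers) | COC(=O)/C(CO)=C/CC[C@@]1(C)O[C@H]1[C@H]1OC(=O)C(CSc2ccccc2)[C@@H]1CO
F3 | step 10 | masked dialdehyde (C13 phenylthio, C11 epimers) | COC(=O)/C(C=O)=C/CC[C@@]1(C)O[C@H]1[C@H]1OC(=O)C(CSc2ccccc2)[C@@H]1C=O
F4 | step 10 | masked macrocycle (18 with C11H–CH2SPh in place of the methylene) | O[C@H]1[C@H]2C(CSc3ccccc3)C(=O)O[C@@H]2[C@@H]2O[C@]2(C)CC/C=C(/C(=O)OC)[C@@H]1O[Si](CC)(CC)CC
F5 | step 10 | sulfoxide of F4 | O[C@H]1[C@H]2C(CS(=O)c3ccccc3)C(=O)O[C@@H]2[C@@H]2O[C@]2(C)CC/C=C(/C(=O)OC)[C@@H]1O[Si](CC)(CC)CC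
F6 | step 8 | tert-butyldimethylsilyl ether of 14 at O8 | COC(=O)/C(COCc1ccc(OC)cc1)=C/CC[C@@]1(C)O[C@H]1[C@H]1OC(=O)C(=C)[C@@H]1CO[Si](C)(C)C(C)(C)C
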